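**Retrosynthetic overview**
1. The last bonds cleaved are the two O–methyl bonds at C5 and C7. Before that, the pyranone ring (ring B, O1–C2 bond) is closed by 6-endo-dig addition of the C8a phenol to an aryl ynone; it is the only ring made, ring A coming from a commercial arene.
2. Key disconnection: C8a–O1 and C4a–C4 are made together by inserting 3,5-dimethoxy-4,6-dimethylbenzyne into the acyl C–O bond of docos-2-ynoic acid.
3. Feature on which this rests: in ring A the O1-bearing C8a and the acyl-bearing C4a are neighbours, C4a lying next to the C5 oxygen and C8a next to the C8 methyl. This is the pattern left when a 3-alkoxyaryne takes an oxygen nucleophile at its remote carbon and an acyl group at the carbon beside the alkoxy group.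
4. The aryne precursor, an ortho-silylaryl triflate, comes from 2,4-dimethoxy-3,5-dimethylphenol by ortho-bromination, O-silylation, retro-Brook shift and triflation. The phenol comes from commercial 2,4-dimethoxy-3-methylbenzaldehyde by CHO-to-CH3 hydrogenolysis, formylation and Dakin oxidation.
5. Docos-2-ynoic acid comes from the propiolic acid dianion and 1-bromononadecane.

Key step: step 7

Remark on the chemistry: the target has no stereocentre, the side chain is read as unbranched nonadecyl, and chromone numbering (O1, C2, C3, C4, C4a, C5 to C8, C8a) is used for these atoms in every intermediate.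

**Route**

Step 1
Reactants: 1 2,4-dimethoxy-3-methylbenzaldehyde
Product: 3 1,3-dimethoxy-2,4-dimethylbenzene, via (2,4-dimethoxy-3-methylphenyl)methanol 2 (not isolated)
Conditions: H2 (3 bar), Pd/C (10%), AcOH, cat. HCl, rt
Reagents that add atoms: none
Why: Catalytic hydrogenation of the electron-rich benzaldehyde gives benzylic alcohol 2, whose C–O bond is hydrogenolysed under the acidic conditions because the ortho and para methoxy groups stabilise benzylic cation character (aldehyde-to-methyl hydrogenolysis over Pd/C).

Step 2
Reactants: 3 1,3-dimethoxy-2,4-dimethylbenzene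
Product: 4 2,4-dimethoxy-3,5-dimethylbenzaldehyde
Conditions: Cl2CHOMe, TiCl4, CH2Cl2, 0 °C; then H2O
Reagents that add atoms: dichloromethyl methyl ether, COC(Cl)Cl; water, O
Why: Rieche formylation (electrophilic aromatic substitution) should go to the one ring CH that is ortho to one methoxy group and para to the other, the remaining CH being meta to both.

Step 3
Reactants: 4 2,4-dimethoxy-3,5-dimethylbenzaldehyde
Product: 6 2,4-dimethoxy-3,5-dimethylphenol, via 2,4-dimethoxy-3,5-dimethylphenyl formate 5 (not isolated)
Conditions: mCPBA, CH2Cl2, 0 °C to rt; then K2CO3, MeOH, rt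
Reagents that add atoms: mCPBA, O=C(OO)c1cccc(Cl)c1
Why: Dakin-type Baeyer–Villiger oxidation, in which the electron-rich aryl group of the Criegee adduct migrates to oxygen in preference to hydride to give formate 5, which mild methanolysis converts to the phenol.

Step 4
Reactants: 6 2,4-dimethoxy-3,5-dimethylphenol
Product: 7 2-bromo-4,6-dimethoxy-3,5-dimethylphenol
Conditions: NBS, cat. i-Pr2NH, CH2Cl2, 0 °C, dark
Reagents that add atoms: N-bromosuccinimide, O=C1CCC(=O)N1Br
Why: Electrophilic aromatic bromination at the single free ring position, which is ortho to the hydroxyl group; low temperature and exclusion of light and water should suppress benzylic bromination and oxidation to a quinone.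

Step 5
Reactants: 7 2-bromo-4,6-dimethoxy-3,5-dimethylphenol
Product: 10 2,4-dimethoxy-3,5-dimethyl-6-(trimethylsilyl)phenyl trifluoromethanesulfonate, via (2-bromo-4,6-dimethoxy-3,5-dimethylphenoxy)trimethylsilane 8 (not isolated), via lithium 2,4-dimethoxy-3,5-dimethyl-6-(trimethylsilyl)phenolate 9 (not isolated)
Conditions: (Me3Si)2NH, THF, reflux, then evaporate; n-BuLi, THF, −78 °C; Tf2O, −78 °C to rt
Reagents that add atoms: hexamethyldisilazane, C[Si](C)(C)N[Si](C)(C)C; trifluoromethanesulfonic anhydride, O=S(=O)(OS(=O)(=O)C(F)(F)F)C(F)(F)F
Why: O-silylation, bromine–lithium exchange and retro-Brook rearrangement (1,3 O-to-C silyl shift in the ortho-lithiated aryl silyl ether) give phenoxide 9, which triflic anhydride traps on oxygen; this is the standard passage from ortho-bromophenols to ortho-silylaryl triflates.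

Step 6
Reactants: 11 propiolic acid; 12 1-bromononadecane
Product: 13 docos-2-ynoic acid
Conditions: n-BuLi (2.1 equiv), THF/HMPA, −78 °C; then 12, −78 °C to rt; aq. HCl
Reagents that add atoms: none
Why: Double deprotonation of propiolic acid gives the lithium carboxylate acetylide, whose acetylide carbon is the more nucleophilic site and is alkylated by the primary bromide in an SN2 reaction promoted by HMPA.

Step 7
Reactants: 10 2,4-dimethoxy-3,5-dimethyl-6-(trimethylsilyl)phenyl trifluoromethanesulfonate; 13 docos-2-ynoic acid
Product: 15 1-(2-hydroxy-4,6-dimethoxy-3,5-dimethylphenyl)docos-2-yn-1-one, via 3,5-dimethoxy-4,6-dimethylbenzyne 14 (not isolated)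
Conditions: 13 (1.0 equiv), 10 (1.5 equiv), CsF (4 equiv), THF, 125 °C, sealed tube
Reagents that add atoms: none
Why: Fluoride removes the silyl group of 10 and triflate leaves to give aryne 14 (C4a≡C8a); the caesium carboxylate of 13 adds through oxygen at C8a, the resulting C4a aryl anion attacks the ester carbonyl to form a four-membered benzoxetene hemiketal alkoxide, and this opens to the phenoxide of ortho-hydroxyaryl ynone 15, a net insertion of the aryne into the acyl C–O bond. The closest known reaction type is the CsF-induced insertion of arynes into the C–O bond of carboxylic acids, arylpropiolic acids included, which gives ortho-hydroxyaryl ketones at elevated temperature, whereas low temperature stops at the aryl ester. No ring of the target closes here (the oxetene is transient) and no stereocentre is formed. The step needs oxygen at C8a and the acyl group at C4a: the C5 methoxy group withdraws inductively, distorts the aryne so that the remote carbon C8a is the more electrophilic, and stabilises the developing charge at C4a, which should outweigh the small opposing effects of the C8 methyl and the C7 methoxy group. It also needs acyl transfer to outrun protonation of the aryl anion, which the intramolecular attack, the high temperature and the use of the acid as limiting component (bifluoride being the only proton source) should favour. Any 15 that already cyclises under the fluoride conditions gives 16, the product of step 8, so the crude mixture can be taken forward.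

Step 8
Reactants: 15 1-(2-hydroxy-4,6-dimethoxy-3,5-dimethylphenyl)docos-2-yn-1-one
Product: 16 5,7-dimethoxy-6,8-dimethyl-2-nonadecyl-4H-chromen-4-one
Conditions: K2CO3, acetone, reflux
Reagents that add atoms: none
Why: 6-endo-dig oxa-Michael addition of the C8a phenoxide to the ynone β-carbon gives a stabilised allenolate and closes the pyranone ring, whereas under aprotic carbonate conditions the 5-exo mode would give an unstabilised vinyl anion and is disfavoured.

Step 9
Reactants: 16 5,7-dimethoxy-6,8-dimethyl-2-nonadecyl-4H-chromen-4-one
Product: 17 5,7-dihydroxy-6,8-dimethyl-2-nonadecyl-4H-chromen-4-one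
Conditions: BBr3 (6 equiv), CH2Cl2, −78 °C to rt; then H2O
Reagents that add atoms: none
Why: Lewis-acid ether cleavage, in which BBr3 coordinates each methoxy oxygen (the C5 one helped by chelation to the C4 carbonyl, the C7 one twisted out of plane between two methyl groups and therefore basic) and bromide removes the methyl group by SN2, the borate esters being hydrolysed on work-up.

**Compound list**
1 | 2,4-dimethoxy-3-methylbenzaldehyde | COc1ccc(C=O)c(OC)c1C | starting material
2 | (2,4-dimethoxy-3-methylphenyl)methanol | COc1ccc(CO)c(OC)c1C | intermediate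
3 | 1,3-dimethoxy-2,4-dimethylbenzene | COc1ccc(C)c(OC)c1C | intermediate
4 | 2,4-dimethoxy-3,5-dimethylbenzaldehyde | COc1c(C)cc(C=O)c(OC)c1C | intermediate
5 | 2,4-dimethoxy-3,5-dimethylphenyl formate | COc1c(C)cc(OC=O)c(OC)c1C | intermediate
6 | 2,4-dimethoxy-3,5-dimethylphenol | COc1c(C)cc(O)c(OC)c1C | intermediate
7 | 2-bromo-4,6-dimethoxy-3,5-dimethylphenol | COc1c(C)c(OC)c(O)c(Br)c1C | intermediate
8 | (2-bromo-4,6-dimethoxy-3,5-dimethylphenoxy)trimethylsilane | COc1c(C)c(OC)c(O[Si](C)(C)C)c(Br)c1C | intermediate
9 | lithium 2,4-dimethoxy-3,5-dimethyl-6-(trimethylsilyl)phenolate | COc1c(C)c(OC)c([O-])c([Si](C)(C)C)c1C.[Li+] | intermediate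
10 | 2,4-dimethoxy-3,5-dimethyl-6-(trimethylsilyl)phenyl trifluoromethanesulfonate | COc1c(C)c(OC)c(OS(=O)(=O)C(F)(F)F)c([Si](C)(C)C)c1C | intermediate
11 | propiolic acid | C#CC(=O)O | starting material
12 | 1-bromononadecane | CCCCCCCCCCCCCCCCCCCBr | starting material
13 | docos-2-ynoic acid | CCCCCCCCCCCCCCCCCCCC#CC(=O)O | intermediate
14 | 3,5-dimethoxy-4,6-dimethylbenzyne | COC1=C(C)C#CC(OC)=C1C | intermediate
15 | 1-(2-hydroxy-4,6-dimethoxy-3,5-dimethylphenyl)docos-2-yn-1-one | CCCCCCCCCCCCCCCCCCCC#CC(=O)c1c(O)c(C)c(OC)c(C)c1OC | intermediate
16 | 5,7-dimethoxy-6,8-dimethyl-2-nonadecyl-4H-chromen-4-one | CCCCCCCCCCCCCCCCCCCc1cc(=O)c2c(OC)c(C)c(OC)c(C)c2o1 | intermediate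
17 | 5,7-dihydroxy-6,8-dimethyl-2-nonadecyl-4H-chromen-4-one | CCCCCCCCCCCCCCCCCCCc1cc(=O)c2c(O)c(C)c(O)c(C)c2o1 | target

**Step count**
Total steps: 9. Longest linear sequence: 8 steps (steps 1 to 5, then 7 to 9); step 6 is a one-step side branch.

**Steps most likely to fail**

Step 7. The C4a aryl anion may be protonated before it reaches the carbonyl, so that only O-arylation occurs. The ynoate may also take up fluoride or phenoxide in conjugate fashion, or the ynoic acid may lose CO2 at 125 °C. The fallback sets out from 10 and comes back at 16. It keeps the aryne for the C8a–O bond but builds C4a–C4 and the side chain by acylation chemistry. 10 is treated with acetic acid and CsF in MeCN at rt, conditions under which arynes O-arylate carboxylic acids, to give 3,5-dimethoxy-2,4-dimethylphenyl acetate F1 under the same regiocontrol by the C5 methoxy group. Fries rearrangement with BF3·OEt2 at 90 °C moves the acetyl group to the only free ring position, C4a, and gives 1-(2-hydroxy-4,6-dimethoxy-3,5-dimethylphenyl)ethan-1-one F2. Claisen condensation of F2 with methyl icosanoate (NaH, THF, reflux) gives 1-(2-hydroxy-4,6-dimethoxy-3,5-dimethylphenyl)docosane-1,3-dione F3. Cyclodehydration of F3 (HCl, AcOH, 80 °C) gives 16.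

Step 8. The phenoxide may close in the 5-exo-dig mode to an alkylidene benzofuranone, or the ynone may degrade under base before closing. The fallback sets out from 15 and comes back at 16. Diethylamine in EtOH at rt adds to the ynone to give (E)-3-(diethylamino)-1-(2-hydroxy-4,6-dimethoxy-3,5-dimethylphenyl)docos-2-en-1-one F4. On warming with a trace of HCl the phenol displaces the amine at the β-carbon by addition–elimination, which can only give the six-membered ring of 16.

Step 6. SN2 alkylation of the poorly soluble propiolate dianion by the long-chain bromide may be slow, leaving bromide unreacted or giving elimination. The fallback sets out from 12 and comes back at 13. Lithium acetylide–ethylenediamine complex (LiC≡CH·H2NCH2CH2NH2) in DMSO at rt gives henicos-1-yne F5. Deprotonation of F5 with n-BuLi in THF at −78 °C, carboxylation with CO2 and acidic work-up give 13.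

**Further compounds**
F1 | step 7 | 3,5-dimethoxy-2,4-dimethylphenyl acetate | CC(=O)Oc1cc(OC)c(C)c(OC)c1C
F2 | step 7 | 1-(2-hydroxy-4,6-dimethoxy-3,5-dimethylphenyl)ethan-1-one | CC(=O)c1c(O)c(C)c(OC)c(C)c1OC
F3 | step 7 | 1-(2-hydroxy-4,6-dimethoxy-3,5-dimethylphenyl)docosane-1,3-dione | CCCCCCCCCCCCCCCCCCCC(=O)CC(=O)c1c(O)c(C)c(OC)c(C)c1OC
F4 | step 8 | (E)-3-(diethylamino)-1-(2-hydroxy-4,6-dimethoxy-3,5-dimethylphenyl)docos-2-en-1-one | CCCCCCCCCCCCCCCCCCC/C(N(CC)CC)=C\C(=O)c1c(O)c(C)c(OC)c(C)c1OC
F5 | step 6 | henicos-1-yne | CCCCCCCCCCCCCCCCCCCC#C
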